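**Conventions.** Upper flavan unit: O1, C2, C3, C4, C4a–C8a; ring A is its benzo ring, ring B the 4-hydroxyphenyl group on C2, ring C the pyran ring. Atoms of the lower unit are written "EGC C8" and so on. "Hexa-O-benzyl-EGC-8-yl" means (2R,3R)-3,5,7-tris(benzyloxy)-2-[3,4,5-tris(benzyloxy)phenyl]chroman-8-yl. Numbers refer to the compound list after the steps.

## Analysis of the target

Target 20 is made of two chromans joined by a single C–C bond from C4 of a 7,4'-dihydroxyflavan that carries no oxygen at C3 to EGC C8 of (−)-epigallocatechin (1). On the EGC side this bond lies between two ortho oxygens, so it is hindered. There are four stereocentres: EGC C2 and C3 (2R,3R, cis) come with 1, while C2 (S) and C4 (R) of the upper unit are 1,3-related across ring C with their aryl groups trans. C4 is separated from the stereocentres of 1 by an aromatic ring, so no dependable relay from the lower unit can be expected. The molecule has seven phenols (one air-sensitive pyrogallol) and one secondary alcohol; free-phenolic 1 epimerises at EGC C2 in base. Both C2–O bonds are benzylic ethers, the C4–EGC C8 bond resembles an acid-labile interflavan bond, and EGC C6 is a strongly nucleophilic arene position. The difficulty is C4, a diarylmethine with no neighbouring heteroatom or carbonyl to set it by, followed by the introduction of ring B at C2 trans to it. The plan rests on one observation about ring C: without ring B, C2 is an aldehyde-level carbon between O1 and C3, so ring C is the lactol of a 3,3-diarylpropanal. Its C3–C4 unit, with C4 bonded to C4a of ring A and to EGC C8, is then a 1,1-diarylethene that has taken up one carbon from carbon monoxide (12).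

## Retrosynthetic reasoning

**20 to 19.** All eight hydroxyls are carried as benzyl ethers and released together in the last step. Benzyl ethers withstand the organolithium, organozinc, rhodium hydride and low-temperature Lewis acid steps, and they come off under neutral conditions that the free polyphenol tolerates.

**19 to 15 and 18.** The bond from C2 to ring B is cut. This makes C2 an acetal carbon and ring B an aryl nucleophile, 18, prepared from bromide 16 through Grignard reagent 17. The forward reaction is a substitution at the anomeric carbon through the cyclic oxocarbenium ion. It is the one place where C4 can hand its configuration to C2, because the nucleophile enters opposite the C4 aryl group and so gives the trans isomer. Cutting O1–C2 instead would leave C2 to be set in an open chain, far from any controlling element. An organometallic is needed and not a plain arene, since the rings already in the substrate are better π-nucleophiles than a simple aryl ether.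

**15 to 14.** The acetate only turns the lactol hydroxyl into a leaving group.

**14 to 11 and 12.** Opening the hemiacetal bond O1–C2 gives hydroxy aldehyde 13, and cutting C2–C3 removes C2 as carbon monoxide (12). What remains, 11, has C3 as a terminal methylene on the future C4. The gain is that ring C's missing carbon arrives as a C1 gas under neutral conditions and that the only stereocentre made is C4, by addition of hydrogen. The forward reaction has to put hydrogen on C4 from one face, the formyl group on the terminal carbon, and must not simply hydrogenate the alkene.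

**11 to 10, then to 4 and 7.** The bond between the alkene carbon and EGC C8 is cut. This separates the chiral-pool half from a simple acetophenone-derived half. A cross-coupling of vinyl triflate 7 with the arylmetal 9 (from bromide 4 through aryllithium 8) makes the hindered bond at a position fixed by the bromine, with no cation and no C6/C8 question. The ring A hydroxyl needs a temporary group other than benzyl. Allyl is taken because a silyl group on a phenol ortho to an enolate or alkoxide can migrate, and an acid-labile group would need acid on an electron-rich diarylethene. Allyl is removed from 10 by zerovalent palladium without acid or base.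

**7 to 6 to 5.** The vinyl triflate comes from the methyl ketone 6 by enolisation, and 6 from the purchased phenol 5 by allylation.

**4 to 3 to 2 to 1.** Bromine is placed at EGC C8 by electrophilic substitution, whose regiochemistry is inherent in per-benzylated flavan-3-ols. Benzylation is done in two stages: the phenols of 1 first under weak base to avoid epimerisation, giving 2, then the secondary alcohol to give 3.

## Alternatives that were turned down

**Alternative 1:** Ring A is built last by cutting C8–C8a and C4a–C5. The upper unit is then the trans-4,6-disubstituted δ-lactone A1, whose carbonyl carbon is the future C8a and whose α-methylene is the future C4a. In the forward step the lithium enolate of ketone A2 attacks the lactone carbonyl through its methyl carbon. Acid then frees the aldehyde, which condenses with the former α-carbon, and loss of water aromatises the ring to phenol A3 with its 7-hydroxyl already differentiated.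
- For it: both stereocentres of ring C are set on a saturated lactone, where a 4,6-trans relation follows from conjugate addition to a 6-aryl-dihydropyranone, and no unprecedented asymmetric catalysis is needed. On this point it is stronger than the chosen route.
- Against it: the conjugate addition must deliver the di-ortho-substituted EGC C8 nucleophile. Acylation opens the lactone to a p-alkoxybenzylic alkoxide at C2, and the acid needed for condensation and aromatisation then acts on a p-alkoxybenzylic C2–O bond, so C2 can ionise and lose its configuration. The annulation must also pick C4a among several enolisable positions.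
- Comparison: six carbons of a purchasable arene are constructed, and A1 alone costs more steps than the whole of 11. The chosen route takes ring A from 5 for nothing and never exposes the assembled flavan to acid.

**Alternative 2:** O1 is removed from between C8a and C2, which contracts ring C to the indanone A4. A peracid then inserts oxygen with migration of the ring A carbon (Baeyer–Villiger oxidation) to give dihydrocoumarin A5, one reduction from lactol 14.
- For it: aryl migrates in preference to the methylene, so the regiochemistry is right. Every reaction type has precedent, which the chosen key step cannot claim, and 3-arylindanones are accessible enantioselectively by known 1,4-additions.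
- Against it: A4 carries three very electron-rich rings, and EGC ring A with its free C6 is attacked by electrophilic peracids. The oxidation of a conjugated aryl ketone is slow, and the benzyloxy group sits meta to the migrating carbon and does not help. The stereocentre of A4 still needs an asymmetric step with the hindered EGC aryl group.
- Comparison: A5 and 14 differ only in oxidation level. This route climbs to the lactone with an oxidant and comes back down, while the chosen route reaches the lactol level directly under reducing, neutral conditions in one step from 11.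

**Alternative 3:** C3–C4 and O1–C2 are cut together. Ring A, O1 and C4 form the ortho-quinone methide A7, generated by dehydration of benzhydrol A6, and C2–C3 comes from vinyl ether A8. A chiral phosphoric acid ionises A6, and the ion-paired A7 adds A8 in a hetero-[4+2] to give acetal A9.
- For it: A6 is one addition step from aryllithium 8 and a protected salicylaldehyde, so it is shorter than the four steps from 4 to 11. A9 is already an acetal that could enter the C-arylation without the acetylation. Acid-catalysed asymmetric cycloadditions of ortho-quinone methides are an established class. On convergence, step count and precedent it is as strong as or stronger than the chosen route.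
- Against it: in A7 the exocyclic carbon bears the EGC ring, whose two ortho oxygens and one para oxygen stabilise the cationic form. The intermediate is therefore long-lived, weakly electrophilic and twisted, the chiral anion has little hold on the face, and a background path through the free cation is likely. Such a cation beside free EGC C6 positions invites Friedel–Crafts oligomerisation, and the acid also threatens A8.
- Comparison: the chosen route never makes C4 cationic. The C4–H bond comes from a metal hydride under neutral conditions and the electron-rich rings stay spectators. The price is that its facial selectivity is unproven.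

Key step: step 8

## Assumptions

- Compounds 1, 5 and 16 are taken as purchased; 1 is the natural (2R,3R) enantiomer that appears as the lower unit of 20.
- The sense of induction of the ligand in step 8 cannot be predicted for this substrate, so both antipodes are to be tried and the matched one used.

## Route

Step 1
Reactants: 1 (−)-epigallocatechin
Product: 2 5,7,3',4',5'-penta-O-benzyl-(−)-epigallocatechin
Conditions: BnBr, K2CO3, DMF, −20 °C → rt, under argon
Reagents that add atoms: benzyl bromide, BrCc1ccccc1
Why: Williamson etherification: K2CO3 ionises only the five phenols, so the secondary 3-hydroxyl stays free; the cold start and exclusion of air keep C-benzylation of EGC ring A, pyrogallol oxidation and base-induced epimerisation at EGC C2 low.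

Step 2
Reactants: 2 5,7,3',4',5'-penta-O-benzyl-(−)-epigallocatechin
Product: 3 3,5,7,3',4',5'-hexa-O-benzyl-(−)-epigallocatechin
Conditions: NaH, BnBr, n-Bu4NI (cat.), DMF, 0 °C → rt
Reagents that add atoms: benzyl bromide, BrCc1ccccc1
Why: Williamson etherification of the sodium alkoxide; with every phenol capped the pyran ring cannot open, so EGC C2 and C3 keep their configuration.

Step 3
Reactants: 3 3,5,7,3',4',5'-hexa-O-benzyl-(−)-epigallocatechin
Product: 4 8-bromo-hexa-O-benzyl-EGC
Conditions: NBS, CH2Cl2, −20 °C → rt
Reagents that add atoms: N-bromosuccinimide, O=C1CCC(=O)N1Br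
Why: Electrophilic aromatic bromination: EGC ring A with three oxygen donors is by far the most reactive ring, and C8 (between one benzyloxy group and the ring oxygen) reacts before C6 (between two benzyloxy groups), the normal outcome for per-benzylated flavan-3-ols; one equivalent avoids dibromination.

Step 4
Reactants: 5 4'-benzyloxy-2'-hydroxyacetophenone
Product: 6 2'-allyloxy-4'-benzyloxyacetophenone
Conditions: allyl bromide, K2CO3, DMF, 60 °C
Reagents that add atoms: allyl bromide, C=CCBr
Why: Williamson etherification of the hydrogen-bonded 2'-hydroxyl; allyl is chosen because it cannot migrate to an enolate, is inert to organozinc reagents and is removed later without acid.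

Step 5
Reactants: 6 2'-allyloxy-4'-benzyloxyacetophenone
Product: 7 1-(2-allyloxy-4-benzyloxyphenyl)vinyl trifluoromethanesulfonate
Conditions: KN(SiMe3)2, THF, −78 °C; PhNTf2, −78 → 0 °C
Reagents that add atoms: N-phenylbis(trifluoromethanesulfonimide), O=S(=O)(N(c1ccccc1)S(=O)(=O)C(F)(F)F)C(F)(F)F
Why: Enol triflate formation: the methyl ketone has a single enolisable site and its potassium enolate is sulfonylated on oxygen; the electron-rich vinyl triflate is passed through base-washed silica and used at once.

Step 6
Reactants: 4 8-bromo-hexa-O-benzyl-EGC, 7 1-(2-allyloxy-4-benzyloxyphenyl)vinyl trifluoromethanesulfonate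
Product: 10 1-(2-allyloxy-4-benzyloxyphenyl)-1-(hexa-O-benzyl-EGC-8-yl)ethene, via 8-lithio-hexa-O-benzyl-EGC 8 (not isolated), via (hexa-O-benzyl-EGC-8-yl)zinc chloride 9 (not isolated)
Conditions: n-BuLi, THF, −78 °C; ZnCl2, −78 °C → rt; then 7, Pd2(dba)3 (cat.), SPhos (cat.), THF, 50 °C
Reagents that add atoms: none
Why: Bromine–lithium exchange, transmetalation to zinc and Negishi coupling: zerovalent palladium inserts quickly into the vinyl C–O bond, and the bulky biarylphosphine SPhos supports transmetalation and reductive elimination with a di-ortho-substituted arylzinc. The hindered bond between the future C4 and EGC C8 forms at the position fixed by the bromine, and no stereocentre is made.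

Step 7
Reactants: 10 1-(2-allyloxy-4-benzyloxyphenyl)-1-(hexa-O-benzyl-EGC-8-yl)ethene
Product: 11 1-(4-benzyloxy-2-hydroxyphenyl)-1-(hexa-O-benzyl-EGC-8-yl)ethene
Conditions: Pd(PPh3)4 (cat.), morpholine, THF, rt
Reagents that add atoms: none
Why: Tsuji–Trost deallylation: zerovalent palladium ionises the aryl allyl ether and morpholine takes up the allyl group; the neutral conditions leave the seven benzyl ethers and the acid-sensitive, electron-rich 1,1-diarylethene untouched.

Step 8
Reactants: 11 1-(4-benzyloxy-2-hydroxyphenyl)-1-(hexa-O-benzyl-EGC-8-yl)ethene, 12 carbon monoxide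
Product: 14 (4R)-7-benzyloxy-4-(hexa-O-benzyl-EGC-8-yl)chroman-2-ol as both anomers, via (3R)-3-(4-benzyloxy-2-hydroxyphenyl)-3-(hexa-O-benzyl-EGC-8-yl)propanal 13 (not isolated)
Conditions: Rh(acac)(CO)2 (cat.), Ph-BPE (cat.; the appropriate enantiomer for the 4R lactol), CO/H2 (1:1, 30 bar), toluene, 80 °C
Reagents that add atoms: carbon monoxide (12), [C-]#[O+]
Why: Proposed new method: the rhodium hydride formed from Rh(acac)(CO)2, the bisphospholane Ph-BPE and CO/H2 binds the alkene of 11 and transfers hydride to the diaryl-substituted carbon while rhodium takes the CH2 terminus (the tertiary dibenzylic alkyl cannot go on to a quaternary aldehyde), CO inserts, and hydrogenolysis of the acyl releases aldehyde 13; the closest known reaction is the rhodium–phosphine hydroformylation of 1-(2-hydroxyaryl)-1-arylethenes to 4-arylchroman-2-ols, which runs without stereocontrol, together with ligand-controlled asymmetric hydroformylation of other 1,1-disubstituted alkenes. The two new skeletal bonds are C2–C3, with C2 supplied by 12, and O1–C2. Ring C closes when the ring A hydroxyl adds to the aldehyde of 13 in a 6-exo-trig hemiacetalisation; the anomeric centre is not controlled and need not be, because step 10 erases it. The C4 stereocentre is created in the hydride transfer and is decided by the alkene face that the chiral ligand lets rhodium bind, and the CO pressure traps the primary alkyl before β-hydride elimination can undo the insertion. The step needs linear regioselectivity, which 1,1-disubstitution secures, chemoselectivity for CO insertion over hydrogenation of the alkene, and face selectivity, for which the substrate offers the contrast between the nearly coplanar hydroxyphenyl ring and the EGC ring that its two ortho oxygens turn perpendicular to the alkene. Because the EGC unit is already a single enantiomer, the two C4 epimers are diastereomers, so a minor epimer can be removed by chromatography. Lactol formation also withdraws the aldehyde from aldol and reduction pathways.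

Step 9
Reactants: 14 (4R)-7-benzyloxy-4-(hexa-O-benzyl-EGC-8-yl)chroman-2-ol
Product: 15 (4R)-2-acetoxy-7-benzyloxy-4-(hexa-O-benzyl-EGC-8-yl)chroman as both anomers
Conditions: Ac2O, pyridine, DMAP (cat.), CH2Cl2, 0 °C → rt
Reagents that add atoms: acetic anhydride, CC(=O)OC(C)=O
Why: O-Acylation of the lactol hydroxyl (the ring tautomer is the resting form of a 3-(2-hydroxyaryl)propanal) installs an anomeric leaving group; both anomers give the same cation in step 10, so the mixture is used as such.

Step 10
Reactants: 15 (4R)-2-acetoxy-7-benzyloxy-4-(hexa-O-benzyl-EGC-8-yl)chroman, 16 1-benzyloxy-4-bromobenzene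
Product: 19 (2S,4R)-7-benzyloxy-2-(4-benzyloxyphenyl)-4-(hexa-O-benzyl-EGC-8-yl)chroman, via 4-benzyloxyphenylmagnesium bromide 17 (not isolated), via 4-benzyloxyphenylzinc bromide 18 (not isolated)
Conditions: 16, Mg, THF, rt; ZnBr2, 0 °C; then 15, BF3·OEt2, CH2Cl2, −78 → −30 °C
Reagents that add atoms: none
Why: Lewis acid-mediated substitution of an anomeric acetate by an organozinc (C-arylation through the cyclic oxocarbenium ion): BF3·OEt2 ionises 15 and the aryl–zinc carbon attacks C2 pseudoaxially on the half-chair cation from the face opposite the bulky C4 aryl group, so the 2,4-trans product forms and C2 (S) is set by substrate control from C4. The arylzinc is used in excess because its ipso carbon outruns the electron-rich rings of a second molecule for the cation, and the low temperature keeps the C2–O1 benzylic ether of the product from re-ionising.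

Step 11
Reactants: 19 (2S,4R)-7-benzyloxy-2-(4-benzyloxyphenyl)-4-(hexa-O-benzyl-EGC-8-yl)chroman
Product: 20 (2R,3R)-8-[(2S,4R)-7-hydroxy-2-(4-hydroxyphenyl)chroman-4-yl]-2-(3,4,5-trihydroxyphenyl)chroman-3,5,7-triol (CNP0220331.1)
Conditions: H2 (1 atm), Pd(OH)2/C, THF/MeOH, rt; filtration under argon
Reagents that add atoms: none
Why: Hydrogenolysis of the eight benzyl ethers (seven aryl, one secondary alkyl) in one operation; no stereocentre is involved, and the air-sensitive polyphenol is filtered and freeze-dried under inert gas.

## Compound list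

1 | (−)-epigallocatechin, (2R,3R)-2-(3,4,5-trihydroxyphenyl)chroman-3,5,7-triol | Oc1cc(O)c2c(c1)O[C@H](c1cc(O)c(O)c(O)c1)[C@H](O)C2 | starting material
2 | 5,7,3',4',5'-penta-O-benzyl-(−)-epigallocatechin (3-hydroxyl free) | c1ccccc1COc1cc(OCc3ccccc3)c2c(c1)O[C@H](c1cc(OCc3ccccc3)c(OCc3ccccc3)c(OCc3ccccc3)c1)[C@H](O)C2 | intermediate
3 | 3,5,7,3',4',5'-hexa-O-benzyl-(−)-epigallocatechin | c1ccccc1COc1cc(OCc3ccccc3)c2c(c1)O[C@H](c1cc(OCc3ccccc3)c(OCc3ccccc3)c(OCc3ccccc3)c1)[C@H](OCc1ccccc1)C2 | intermediate
4 | 8-bromo-hexa-O-benzyl-EGC | Brc1c(OCc3ccccc3)cc(OCc3ccccc3)c2c1O[C@H](c1cc(OCc3ccccc3)c(OCc3ccccc3)c(OCc3ccccc3)c1)[C@H](OCc1ccccc1)C2 | intermediate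
5 | 4'-benzyloxy-2'-hydroxyacetophenone | CC(=O)c1ccc(OCc2ccccc2)cc1O | starting material
6 | 2'-allyloxy-4'-benzyloxyacetophenone | CC(=O)c1ccc(OCc2ccccc2)cc1OCC=C | intermediate
7 | 1-(2-allyloxy-4-benzyloxyphenyl)vinyl trifluoromethanesulfonate | C=C(OS(=O)(=O)C(F)(F)F)c1ccc(OCc2ccccc2)cc1OCC=C | intermediate
8 | 8-lithio-hexa-O-benzyl-EGC | [Li]c1c(OCc3ccccc3)cc(OCc3ccccc3)c2c1O[C@H](c1cc(OCc3ccccc3)c(OCc3ccccc3)c(OCc3ccccc3)c1)[C@H](OCc1ccccc1)C2 | intermediate (not isolated)
9 | (hexa-O-benzyl-EGC-8-yl)zinc chloride | Cl[Zn]c1c(OCc3ccccc3)cc(OCc3ccccc3)c2c1O[C@H](c1cc(OCc3ccccc3)c(OCc3ccccc3)c(OCc3ccccc3)c1)[C@H](OCc1ccccc1)C2 | intermediate (not isolated)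
10 | 1-(2-allyloxy-4-benzyloxyphenyl)-1-(hexa-O-benzyl-EGC-8-yl)ethene | C=C(c1ccc(OCc2ccccc2)cc1OCC=C)c1c(OCc3ccccc3)cc(OCc3ccccc3)c2c1O[C@H](c1cc(OCc3ccccc3)c(OCc3ccccc3)c(OCc3ccccc3)c1)[C@H](OCc1ccccc1)C2 | intermediate
11 | 1-(4-benzyloxy-2-hydroxyphenyl)-1-(hexa-O-benzyl-EGC-8-yl)ethene | C=C(c1ccc(OCc2ccccc2)cc1O)c1c(OCc3ccccc3)cc(OCc3ccccc3)c2c1O[C@H](c1cc(OCc3ccccc3)c(OCc3ccccc3)c(OCc3ccccc3)c1)[C@H](OCc1ccccc1)C2 | intermediate
12 | carbon monoxide | [C-]#[O+] | starting material
13 | (3R)-3-(4-benzyloxy-2-hydroxyphenyl)-3-(hexa-O-benzyl-EGC-8-yl)propanal | O=CC[C@@H](c3c(OCc5ccccc5)cc(OCc5ccccc5)c4c3O[C@H](c3cc(OCc5ccccc5)c(OCc5ccccc5)c(OCc5ccccc5)c3)[C@H](OCc3ccccc3)C4)c1ccc(OCc2ccccc2)cc1O | intermediate (not isolated)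
14 | (4R)-7-benzyloxy-4-(hexa-O-benzyl-EGC-8-yl)chroman-2-ol, both anomers | OC1C[C@@H](c3c(OCc5ccccc5)cc(OCc5ccccc5)c4c3O[C@H](c3cc(OCc5ccccc5)c(OCc5ccccc5)c(OCc5ccccc5)c3)[C@H](OCc3ccccc3)C4)c2ccc(OCc3ccccc3)cc2O1 | intermediate
15 | (4R)-2-acetoxy-7-benzyloxy-4-(hexa-O-benzyl-EGC-8-yl)chroman, both anomers | CC(=O)OC1C[C@@H](c3c(OCc5ccccc5)cc(OCc5ccccc5)c4c3O[C@H](c3cc(OCc5ccccc5)c(OCc5ccccc5)c(OCc5ccccc5)c3)[C@H](OCc3ccccc3)C4)c2ccc(OCc3ccccc3)cc2O1 | intermediate
16 | 1-benzyloxy-4-bromobenzene | Brc1ccc(OCc2ccccc2)cc1 | starting material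
17 | 4-benzyloxyphenylmagnesium bromide | Br[Mg]c1ccc(OCc2ccccc2)cc1 | intermediate (not isolated)
18 | 4-benzyloxyphenylzinc bromide | Br[Zn]c1ccc(OCc2ccccc2)cc1 | intermediate (not isolated)
19 | (2S,4R)-7-benzyloxy-2-(4-benzyloxyphenyl)-4-(hexa-O-benzyl-EGC-8-yl)chroman | c1ccccc1COc1ccc([C@@H]2C[C@@H](c3c(OCc5ccccc5)cc(OCc5ccccc5)c4c3O[C@H](c3cc(OCc5ccccc5)c(OCc5ccccc5)c(OCc5ccccc5)c3)[C@H](OCc3ccccc3)C4)c3ccc(OCc5ccccc5)cc3O2)cc1 | intermediate
20 | (2R,3R)-8-[(2S,4R)-7-hydroxy-2-(4-hydroxyphenyl)chroman-4-yl]-2-(3,4,5-trihydroxyphenyl)chroman-3,5,7-triol | Oc1ccc([C@@H]2C[C@@H](c3c(O)cc(O)c4c3O[C@H](c3cc(O)c(O)c(O)c3)[C@H](O)C4)c3ccc(O)cc3O2)cc1 | target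

## Step count and least certain steps

Total: 11 steps. Longest linear sequence: 9 steps (steps 1, 2, 3, 6, 7, 8, 9, 10, 11, from 1).

**Step 8 (key step, proposed new method).**
- Most likely failure: poor facial selectivity in the hydride transfer, because no ligand has yet been shown to tell two aryl groups apart on a 1,1-diarylethene and the resident EGC centres may work against the ligand. Second to that is slow turnover of the hindered alkene, with hydrogenation of the double bond gaining ground at the temperature needed.
- Fallback on known chemistry: it sets out from 5 and from arylzinc 9 (made from 4 as in step 6) and rejoins the route at 14. Ketone 5 is condensed with diethyl carbonate (NaH, toluene, reflux) to 7-benzyloxy-4-hydroxycoumarin F1. Tf2O and Et3N convert F1 to 7-benzyloxy-2-oxo-2H-chromen-4-yl trifluoromethanesulfonate F2. Negishi coupling of F2 with 9 (Pd2(dba)3, SPhos, THF) gives 7-benzyloxy-4-(hexa-O-benzyl-EGC-8-yl)coumarin F3. Asymmetric 1,4-reduction with a copper hydride catalyst (Cu(OAc)2, DTBM-SEGPHOS of the matched hand, diethoxymethylsilane, t-BuOH, toluene), a reaction established for 4-arylcoumarins, gives (4R)-7-benzyloxy-4-(hexa-O-benzyl-EGC-8-yl)chroman-2-one F4 (the same compound as A5). i-Bu2AlH in toluene at −78 °C reduces F4 to lactol 14.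

**Step 10.**
- Most likely failure: capture of the oxocarbenium ion by an electron-rich ring of a second molecule, loss of a proton from C3 to give the 4H-chromene, or erosion of the trans preference if the cation is attacked through a less ordered transition state.
- Fallback: it sets out from 14 and rejoins at 19, and it moves control of C2 from the substrate to a reagent. Excess Grignard reagent 17 adds to the open aldehyde form of 14 to give (3R)-3-(4-benzyloxy-2-hydroxyphenyl)-1-(4-benzyloxyphenyl)-3-(hexa-O-benzyl-EGC-8-yl)propan-1-ol F5 as both C1 epimers. MnO2 in CH2Cl2 oxidises the benzylic alcohol to (3R)-3-(4-benzyloxy-2-hydroxyphenyl)-1-(4-benzyloxyphenyl)-3-(hexa-O-benzyl-EGC-8-yl)propan-1-one F6. CBS reduction ((S)-Me-CBS oxazaborolidine, BH3·SMe2, THF) gives the (1R,3R)-alcohol F7. Mitsunobu cyclisation (PPh3, DIAD, THF, 0 °C) closes O1–C2 with inversion to give 19.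

**Step 6.**
- Most likely failure: loss of triflate 7 by ionisation or hydrolysis back to the ketone, and slow transmetalation of the di-ortho-substituted arylzinc, so that protonated material corresponding to 3 is recovered.
- Fallback: it sets out from 4 (through 8) and 6 and rejoins at 10, avoiding both palladium and the triflate. Aryllithium 8 is stirred with anhydrous CeCl3 at −78 °C and added to ketone 6; the cerium reagent suppresses enolisation and gives 1-(2-allyloxy-4-benzyloxyphenyl)-1-(hexa-O-benzyl-EGC-8-yl)ethanol F8. MsCl and Et3N (CH2Cl2, 0 °C) dehydrate F8 to 10.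

**Step 11.**
- Most likely failure: incomplete cleavage of the hindered aryl benzyl ethers and of the secondary alkyl benzyl ether, reductive opening of the benzylic C2–O1 bond of ring C on long exposure, and air oxidation of the pyrogallol during isolation.
- Fallback: it sets out from 19 and ends at 20 with no new compound (F0). The benzyl ethers are cleaved by a Lewis acid instead of hydrogen: BCl3 with pentamethylbenzene as cation scavenger, CH2Cl2, −78 °C.

## Further compounds

F1 | step 8 | 7-benzyloxy-4-hydroxycoumarin | O=C1C=C(O)c2ccc(OCc3ccccc3)cc2O1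
F2 | step 8 | 7-benzyloxy-2-oxo-2H-chromen-4-yl trifluoromethanesulfonate | O=C1C=C(OS(=O)(=O)C(F)(F)F)c2ccc(OCc3ccccc3)cc2O1
F3 | step 8 | 7-benzyloxy-4-(hexa-O-benzyl-EGC-8-yl)coumarin | O=C1C=C(c3c(OCc5ccccc5)cc(OCc5ccccc5)c4c3O[C@H](c3cc(OCc5ccccc5)c(OCc5ccccc5)c(OCc5ccccc5)c3)[C@H](OCc3ccccc3)C4)c2ccc(OCc3ccccc3)cc2O1
F4 | step 8 | (4R)-7-benzyloxy-4-(hexa-O-benzyl-EGC-8-yl)chroman-2-one | O=C1C[C@@H](c3c(OCc5ccccc5)cc(OCc5ccccc5)c4c3O[C@H](c3cc(OCc5ccccc5)c(OCc5ccccc5)c(OCc5ccccc5)c3)[C@H](OCc3ccccc3)C4)c2ccc(OCc3ccccc3)cc2O1
F5 | step 10 | (3R)-3-(4-benzyloxy-2-hydroxyphenyl)-1-(4-benzyloxyphenyl)-3-(hexa-O-benzyl-EGC-8-yl)propan-1-ol, both C1 epimers | c1ccccc1COc1ccc(C(O)C[C@@H](c3c(OCc5ccccc5)cc(OCc5ccccc5)c4c3O[C@H](c3cc(OCc5ccccc5)c(OCc5ccccc5)c(OCc5ccccc5)c3)[C@H](OCc3ccccc3)C4)c3ccc(OCc5ccccc5)cc3O)cc1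
F6 | step 10 | (3R)-3-(4-benzyloxy-2-hydroxyphenyl)-1-(4-benzyloxyphenyl)-3-(hexa-O-benzyl-EGC-8-yl)propan-1-one | c1ccccc1COc1ccc(C(=O)C[C@@H](c3c(OCc5ccccc5)cc(OCc5ccccc5)c4c3O[C@H](c3cc(OCc5ccccc5)c(OCc5ccccc5)c(OCc5ccccc5)c3)[C@H](OCc3ccccc3)C4)c3ccc(OCc5ccccc5)cc3O)cc1
F7 | step 10 | (1R,3R)-3-(4-benzyloxy-2-hydroxyphenyl)-1-(4-benzyloxyphenyl)-3-(hexa-O-benzyl-EGC-8-yl)propan-1-ol | c1ccccc1COc1ccc([C@H](O)C[C@@H](c3c(OCc5ccccc5)cc(OCc5ccccc5)c4c3O[C@H](c3cc(OCc5ccccc5)c(OCc5ccccc5)c(OCc5ccccc5)c3)[C@H](OCc3ccccc3)C4)c3ccc(OCc5ccccc5)cc3O)cc1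
F8 | step 6 | 1-(2-allyloxy-4-benzyloxyphenyl)-1-(hexa-O-benzyl-EGC-8-yl)ethanol, both carbinol epimers | CC(O)(c1ccc(OCc2ccccc2)cc1OCC=C)c1c(OCc3ccccc3)cc(OCc3ccccc3)c2c1O[C@H](c1cc(OCc3ccccc3)c(OCc3ccccc3)c(OCc3ccccc3)c1)[C@H](OCc1ccccc1)C2
F0 | step 11 | none | none
A1 | alternative 1 | (4R,6S)-6-(4-benzyloxyphenyl)-4-(hexa-O-benzyl-EGC-8-yl)tetrahydro-2H-pyran-2-one | c1ccccc1COc1ccc([C@@H]2C[C@@H](c3c(OCc5ccccc5)cc(OCc5ccccc5)c4c3O[C@H](c3cc(OCc5ccccc5)c(OCc5ccccc5)c(OCc5ccccc5)c3)[C@H](OCc3ccccc3)C4)CC(=O)O2)cc1
A2 | alternative 1 | 4,4-dimethoxybutan-2-one | CC(=O)CC(OC)OC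
A3 | alternative 1 | (2S,4R)-2-(4-benzyloxyphenyl)-4-(hexa-O-benzyl-EGC-8-yl)chroman-7-ol | c1ccccc1COc1ccc([C@@H]2C[C@@H](c3c(OCc5ccccc5)cc(OCc5ccccc5)c4c3O[C@H](c3cc(OCc5ccccc5)c(OCc5ccccc5)c(OCc5ccccc5)c3)[C@H](OCc3ccccc3)C4)c3ccc(O)cc3O2)cc1
A4 | alternative 2 | (3R)-6-benzyloxy-3-(hexa-O-benzyl-EGC-8-yl)indan-1-one | O=C1C[C@@H](c3c(OCc5ccccc5)cc(OCc5ccccc5)c4c3O[C@H](c3cc(OCc5ccccc5)c(OCc5ccccc5)c(OCc5ccccc5)c3)[C@H](OCc3ccccc3)C4)c2ccc(OCc3ccccc3)cc12
A5 | alternative 2 | (4R)-7-benzyloxy-4-(hexa-O-benzyl-EGC-8-yl)chroman-2-one | O=C1C[C@@H](c3c(OCc5ccccc5)cc(OCc5ccccc5)c4c3O[C@H](c3cc(OCc5ccccc5)c(OCc5ccccc5)c(OCc5ccccc5)c3)[C@H](OCc3ccccc3)C4)c2ccc(OCc3ccccc3)cc2O1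
A6 | alternative 3 | (4-benzyloxy-2-hydroxyphenyl)(hexa-O-benzyl-EGC-8-yl)methanol, carbinol centre undefined | OC(c1ccc(OCc2ccccc2)cc1O)c1c(OCc3ccccc3)cc(OCc3ccccc3)c2c1O[C@H](c1cc(OCc3ccccc3)c(OCc3ccccc3)c(OCc3ccccc3)c1)[C@H](OCc1ccccc1)C2
A7 | alternative 3 | 3-benzyloxy-6-[(hexa-O-benzyl-EGC-8-yl)methylidene]cyclohexa-2,4-dien-1-one (ring A ortho-quinone methide) | O=C1C=C(OCc2ccccc2)C=CC1=Cc1c(OCc3ccccc3)cc(OCc3ccccc3)c2c1O[C@H](c1cc(OCc3ccccc3)c(OCc3ccccc3)c(OCc3ccccc3)c1)[C@H](OCc1ccccc1)C2
A8 | alternative 3 | ethyl vinyl ether | C=COCC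
A9 | alternative 3 | (4R)-7-benzyloxy-2-ethoxy-4-(hexa-O-benzyl-EGC-8-yl)chroman, both C2 epimers | CCOC1C[C@@H](c3c(OCc5ccccc5)cc(OCc5ccccc5)c4c3O[C@H](c3cc(OCc5ccccc5)c(OCc5ccccc5)c(OCc5ccccc5)c3)[C@H](OCc3ccccc3)C4)c2ccc(OCc3ccccc3)cc2O1
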